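**Plan**

Labels: ring A = the cyclohexadienone ring (C1 = C=O; C2–C3 and C6–C5 = the two CH=CH edges; C4 carries the exocyclic carbon C7); ring B = 4-hydroxyphenyl on C7; ring C = central benzene; ring D = 4-hydroxyphenyl on ring C; ring E = phenol ring of the arylethynyl group.
Retrosynthesis: remove the protecting groups and return a hydride to C7 (leuco phenol); cut ring A at C2–C3 (ring-closing condensation) and at C4–C5 (Michael addition) to a 3,3-diarylpropanal plus but-3-yn-2-one; cut C7–ring B (conjugate addition to a ring C cinnamaldehyde); cut ring C–ring D (Suzuki–Miyaura), ring C–alkyne (Sonogashira) and ring C–C7 (aryllithium plus vinylogous formamide) back to (2-bromo-4-chlorophenyl)methanol.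
Forward: ring C first receives the C7–C4–C3 enal chain, then the ring E alkyne and ring D; ring B is added to C7; ring A is then built de novo in one operation; the C7 hydrogen, kept as a temporary oxidation-level helper, is oxidised off and acid deprotection finishes.
Enabling feature: in ring A the oxygen on C1 is para to C4, which bears the benzhydrylic C7. C3–C4 is therefore the CHO/α-CH2 pair of a 3,3-diarylpropanal and C5–C6–C1(=O)–C2 is but-3-yn-2-one; in the open-chain adduct the methyl-ketone carbon C2 and the formyl-derived carbon C3 sit 1,6 across C5=C6, and closure is driven by aromatisation. Rings A and B are tautomers of each other, so either may be the ring made de novo.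
Stereochemistry: the target has no stereocentre and C4=C7 is not stereogenic (C3 and C5 are constitutionally identical); the racemic C7 centre of the propanal and of the leuco phenol is erased in step 7.

Key step: step 6

Assumption: 1-ethynyl-4-(methoxymethoxy)benzene is taken as a catalogue compound; if not stocked it is one MOM protection away from 4-ethynylphenol.
Abbreviations in names: TBS = tert-butyldimethylsilyl; MOM = methoxymethyl; ArB = 4-(MOMO)phenyl; ArC = 3-(TBSOCH2)-6-[4-(MOMO)phenyl]-2-{[4-(MOMO)phenyl]ethynyl}phenyl.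

**Route**

Step 1
Reactants: 1 (2-bromo-4-chlorophenyl)methanol
Product: 2 tert-butyl[(2-bromo-4-chlorophenyl)methoxy]dimethylsilane
Conditions: TBSCl, imidazole, DMF, rt
Reagents that add atoms: tert-butyldimethylsilyl chloride (TBSCl), CC(C)(C)[Si](C)(C)Cl
Why: Standard silylation of a primary benzylic alcohol; the TBS ether should survive the amide base, both palladium couplings, the Grignard/copper step and ethoxide, and falls in the final acid step.

Step 2
Reactants: 2 tert-butyl[(2-bromo-4-chlorophenyl)methoxy]dimethylsilane; 3 (2E)-3-(dimethylamino)prop-2-enal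
Product: 6 (2E)-3-[2-bromo-6-chloro-3-(TBSOCH2)phenyl]prop-2-enal, via aryllithium 4 (not isolated), via lithium allylic alkoxide 5 (not isolated)
Conditions: LiN(i-Pr)2 (LDA), THF, −78 °C; then 3, −78 → −20 °C; then 1 M aq. HCl, 0 °C
Reagents that add atoms: none
Why: The amide base should remove the most acidic ring proton, the one flanked by Br and Cl (ortho-lithiation between two halogens, no halogen–lithium exchange), and the aryllithium adds to the vinylogous formamide, acid work-up expelling dimethylamine to give the (E)-enal (vinylogous formylation).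

Step 3
Reactants: 6 (2E)-3-[2-bromo-6-chloro-3-(TBSOCH2)phenyl]prop-2-enal; 7 1-ethynyl-4-(methoxymethoxy)benzene
Product: 8 (2E)-3-[6-chloro-2-{[4-(MOMO)phenyl]ethynyl}-3-(TBSOCH2)phenyl]prop-2-enal
Conditions: PdCl2(PPh3)2 (3 mol %), CuI (5 mol %), Et3N, THF, 60 °C
Reagents that add atoms: none
Why: Sonogashira coupling in which the triphenylphosphine–palladium catalyst should insert into the C–Br bond and leave the C–Cl bond, while the tertiary amine does not add to the enal.

Step 4
Reactants: 8 (2E)-3-[6-chloro-2-{[4-(MOMO)phenyl]ethynyl}-3-(TBSOCH2)phenyl]prop-2-enal; 9 [4-(methoxymethoxy)phenyl]boronic acid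
Product: 10 (2E)-3-(ArC)prop-2-enal
Conditions: Pd(OAc)2 (2 mol %), SPhos (4 mol %), K3PO4, toluene/H2O, 90 °C
Reagents that add atoms: none
Why: Suzuki–Miyaura coupling of the remaining, only mono-ortho-substituted aryl chloride with a dialkylbiarylphosphine–palladium catalyst; the enal has no enolisable hydrogen and the alkyne, acetals and silyl ether are inert to aqueous phosphate.

Step 5
Reactants: 10 (2E)-3-(ArC)prop-2-enal; 11 1-bromo-4-(methoxymethoxy)benzene
Product: 14 3-(ArB)-3-(ArC)propanal (racemic), via aryl Grignard reagent 12 (not isolated), via trimethylsilyl enol ether 13 (not isolated)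
Conditions: 11, Mg, THF, 40 °C; then CuBr·SMe2 (10 mol %), TMSCl, 10, THF, −78 → −30 °C; then 1 M aq. HCl, THF, 0 °C
Reagents that add atoms: none
Why: Chlorosilane-accelerated copper-catalysed 1,4-addition of an aryl Grignard reagent to an enal, which favours conjugate over carbonyl addition and traps the enolate as silyl enol ether 13 (hydrolysed on work-up); the rod-like ethynyl substituent should leave one face of C7 open, and the new C7 stereocentre forms racemic and is erased in step 7.

Step 6
Reactants: 14 3-(ArB)-3-(ArC)propanal; 15 but-3-yn-2-one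
Product: 18 4-[(ArB)(ArC)methyl]phenol (racemic), via pyrrolidine enamine 16 (not isolated), via aminodienone 17 (not isolated)
Conditions: pyrrolidine (1.05 equiv), 4 Å molecular sieves, toluene, rt, then evaporation; 15 (1.3 equiv), EtOH, 0 °C → rt; then NaOEt (2 equiv), EtOH, 70 °C; AcOH quench
Reagents that add atoms: none
Why: Enamine 16 should attack the terminal alkyne carbon of 15 through C4 (Stork enamine Michael addition, as in the first stage of a Bohlmann–Rahtz sequence), and proton transfer in ethanol gives the push–pull aminodienone 17, in which C4 is joined to C5. Ethoxide then generates the C2 enolate, and the C2–C3 bond forms by disrotatory 6π-electrocyclisation of the resulting 1-amino-5-oxidohexatriene (equivalent to a 6-exo-trig aldol-type attack of C2 on the aminomethine carbon C3), after which pyrrolidine is expelled and ring A emerges directly as the aromatic phenolate. The closest known reaction types are the Jutz-type benzannulation of δ-aminodienones, the phenol synthesis from vinamidinium salts and methyl ketones, and the base-induced conversion of 2-methylpyrylium pseudobases into phenols. No stereocentre is formed in ring A; the racemic C7 centre is not touched and is removed in step 7. The step needs carbon–carbon bond formation at C4 instead of [2+2] cycloaddition or amine addition to the ynone, which the protic solvent (fast protonation of the zwitterion) and the preformed enamine without free amine should secure; it needs a cis C5=C6 geometry, which the low rotational barrier of the vinylogous amide and reversible ethoxide addition at C5 provide; and C2-to-C3 is the only nucleophile–electrophile pairing in 17 that can give a six-membered carbocycle. The primary TBS ether, the three MOM acetals and the diarylalkyne are inert to pyrrolidine and ethoxide.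

Step 7
Reactants: 18 4-[(ArB)(ArC)methyl]phenol
Product: 19 4-[(ArB)(ArC)methylidene]cyclohexa-2,5-dien-1-one
Conditions: DDQ (1.05 equiv), CH2Cl2, 0 °C → rt
Reagents that add atoms: none
Why: Quinone dehydrogenation of a 4-benzhydrylphenol to the fuchsone (the classical leuco-to-dye oxidation): hydride loss from C7, activated by the ring A phenol and by ring B, then loss of the phenolic proton, should remove the temporary C7 hydrogen and its stereocentre, while no other C–H bond is comparably activated.

Step 8
Reactants: 19 4-[(ArB)(ArC)methylidene]cyclohexa-2,5-dien-1-one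
Product: 20 selaginellin
Conditions: 3 M aq. HCl, THF, 45 °C; then aq. NaHCO3 to pH 6–7
Reagents that add atoms: none
Why: Acid hydrolysis of the three aryl MOM acetals and of the primary TBS ether; the fuchsone is only reversibly protonated or hydrated at C7 in acid and should return to the quinone methide on neutralisation, and the hydroxymethyl group cannot reach C7 or add to the alkyne under these conditions.

**Compound list**

1 | (2-bromo-4-chlorophenyl)methanol | OCc1ccc(Cl)cc1Br | starting material
2 | tert-butyl[(2-bromo-4-chlorophenyl)methoxy]dimethylsilane | CC(C)(C)[Si](C)(C)OCc1ccc(Cl)cc1Br | intermediate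
3 | (2E)-3-(dimethylamino)prop-2-enal | CN(C)/C=C/C=O | starting material
4 | [2-bromo-6-chloro-3-(TBSOCH2)phenyl]lithium | [Li]c1c(Cl)ccc(CO[Si](C)(C)C(C)(C)C)c1Br | intermediate
5 | lithium (2E)-1-[2-bromo-6-chloro-3-(TBSOCH2)phenyl]-3-(dimethylamino)prop-2-en-1-olate (racemic) | [Li]OC(/C=C/N(C)C)c1c(Cl)ccc(CO[Si](C)(C)C(C)(C)C)c1Br | intermediate
6 | (2E)-3-[2-bromo-6-chloro-3-(TBSOCH2)phenyl]prop-2-enal | O=C/C=C/c1c(Cl)ccc(CO[Si](C)(C)C(C)(C)C)c1Br | intermediate
7 | 1-ethynyl-4-(methoxymethoxy)benzene | C#Cc1ccc(OCOC)cc1 | starting material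
8 | (2E)-3-[6-chloro-2-{[4-(MOMO)phenyl]ethynyl}-3-(TBSOCH2)phenyl]prop-2-enal | O=C/C=C/c1c(Cl)ccc(CO[Si](C)(C)C(C)(C)C)c1C#Cc1ccc(OCOC)cc1 | intermediate
9 | [4-(methoxymethoxy)phenyl]boronic acid | COCOc1ccc(B(O)O)cc1 | starting material
10 | (2E)-3-(ArC)prop-2-enal | O=C/C=C/c1c(-c2ccc(OCOC)cc2)ccc(CO[Si](C)(C)C(C)(C)C)c1C#Cc1ccc(OCOC)cc1 | intermediate
11 | 1-bromo-4-(methoxymethoxy)benzene | COCOc1ccc(Br)cc1 | starting material
12 | [4-(methoxymethoxy)phenyl]magnesium bromide | COCOc1ccc([Mg]Br)cc1 | intermediate
13 | trimethyl{[3-(ArB)-3-(ArC)prop-1-en-1-yl]oxy}silane (E/Z mixture, racemic) | C[Si](C)(C)OC=CC(c1ccc(OCOC)cc1)c1c(-c2ccc(OCOC)cc2)ccc(CO[Si](C)(C)C(C)(C)C)c1C#Cc1ccc(OCOC)cc1 | intermediate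
14 | 3-(ArB)-3-(ArC)propanal (racemic) | O=CCC(c1ccc(OCOC)cc1)c1c(-c2ccc(OCOC)cc2)ccc(CO[Si](C)(C)C(C)(C)C)c1C#Cc1ccc(OCOC)cc1 | intermediate
15 | but-3-yn-2-one | CC(=O)C#C | starting material
16 | 1-[(1E)-3-(ArB)-3-(ArC)prop-1-en-1-yl]pyrrolidine (racemic) | N1(CCCC1)/C=C/C(c1ccc(OCOC)cc1)c1c(-c2ccc(OCOC)cc2)ccc(CO[Si](C)(C)C(C)(C)C)c1C#Cc1ccc(OCOC)cc1 | intermediate
17 | 6-(ArB)-6-(ArC)-5-(pyrrolidin-1-ylmethylidene)hex-3-en-2-one (E/Z mixture, racemic) | CC(=O)C=CC(=CN1CCCC1)C(c1ccc(OCOC)cc1)c1c(-c2ccc(OCOC)cc2)ccc(CO[Si](C)(C)C(C)(C)C)c1C#Cc1ccc(OCOC)cc1 | intermediate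
18 | 4-[(ArB)(ArC)methyl]phenol (racemic) | Oc1ccc(cc1)C(c1ccc(OCOC)cc1)c1c(-c2ccc(OCOC)cc2)ccc(CO[Si](C)(C)C(C)(C)C)c1C#Cc1ccc(OCOC)cc1 | intermediate
19 | 4-[(ArB)(ArC)methylidene]cyclohexa-2,5-dien-1-one | O=C1C=CC(=C(c2ccc(OCOC)cc2)c2c(-c3ccc(OCOC)cc3)ccc(CO[Si](C)(C)C(C)(C)C)c2C#Cc2ccc(OCOC)cc2)C=C1 | intermediate
20 | selaginellin, 4-{[3-(hydroxymethyl)-6-(4-hydroxyphenyl)-2-[(4-hydroxyphenyl)ethynyl]phenyl](4-hydroxyphenyl)methylidene}cyclohexa-2,5-dien-1-one | O=C1C=CC(=C(c2ccc(O)cc2)c2c(-c3ccc(O)cc3)ccc(CO)c2C#Cc2ccc(O)cc2)C=C1 | target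

**Summary**

Total step count: 8. Longest linear sequence: 8 steps (from 1).

Steps most likely to fail:

1. Step 6. The enamine and the ynone may combine by [2+2] cycloaddition and ring opening (two-carbon insertion) instead of Michael addition, the ynone may be consumed by amine addition or polymerisation, or the aminodienone may stall before ring closure because C5=C6 isomerises too slowly. Fallback, from 14 (through its enamine 16): a Robinson-type annulation one oxidation level lower. Enamine 16 and methyl vinyl ketone (dioxane, rt; then AcOH, NaOAc, H2O, 80 °C) should give, through 2-[(ArB)(ArC)methyl]-5-oxohexanal F1, 4-[(ArB)(ArC)methyl]cyclohex-2-en-1-one F2; ring A is closed by the same C2–C3 aldol condensation, without any alkene-geometry or cycloaddition issue. The kinetic silyl dienol ether trimethyl({4-[(ArB)(ArC)methyl]cyclohexa-1,5-dien-1-yl}oxy)silane F3 (LDA, TMSCl, THF, −78 °C) is then dehydrogenated by Saegusa–Ito oxidation (Pd(OAc)2, MeCN, rt) to the cross-conjugated dienone, which is the keto tautomer of 18 and aromatises to 18, where the route is rejoined.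

2. Step 5. Conjugate addition at C7, flanked by ring D and the alkyne, may be so slow that carbonyl addition of the Grignard reagent takes over. Fallback, from 8: the order of assembly and the organometallic manifold are both changed. A rhodium-catalysed Hayashi–Miyaura 1,4-addition of boronic acid 9 ([Rh(OH)(cod)]2, dioxane/H2O, 50 °C) is run on enal 8, where C7 is flanked by chlorine instead of ring D, and should give 3-(ArB)-3-[6-chloro-2-{[4-(MOMO)phenyl]ethynyl}-3-(TBSOCH2)phenyl]propanal F4. Suzuki–Miyaura coupling of F4 with 9 (Pd(OAc)2, SPhos, KF, THF/H2O, 60 °C) then installs ring D and returns to 14.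

3. Step 2. Aryllithium 4 may lose lithium halide (aryne formation) or suffer halogen migration before it adds to the weakly electrophilic vinylogous formamide. Fallback, from 2: aryllithium 4 is trapped at −78 °C with N,N-dimethylformamide, a fast quench, to give 2-bromo-6-chloro-3-(TBSOCH2)benzaldehyde F5. F5 is homologated by Wittig reaction with (triphenylphosphoranylidene)acetaldehyde (toluene, 80 °C) to rejoin the route at 6.

Further compounds
F1 | step 6 | 2-[(ArB)(ArC)methyl]-5-oxohexanal | CC(=O)CCC(C=O)C(c1ccc(OCOC)cc1)c1c(-c2ccc(OCOC)cc2)ccc(CO[Si](C)(C)C(C)(C)C)c1C#Cc1ccc(OCOC)cc1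
F2 | step 6 | 4-[(ArB)(ArC)methyl]cyclohex-2-en-1-one | O=C1CCC(C=C1)C(c1ccc(OCOC)cc1)c1c(-c2ccc(OCOC)cc2)ccc(CO[Si](C)(C)C(C)(C)C)c1C#Cc1ccc(OCOC)cc1
F3 | step 6 | trimethyl({4-[(ArB)(ArC)methyl]cyclohexa-1,5-dien-1-yl}oxy)silane | C[Si](C)(C)OC1=CCC(C=C1)C(c1ccc(OCOC)cc1)c1c(-c2ccc(OCOC)cc2)ccc(CO[Si](C)(C)C(C)(C)C)c1C#Cc1ccc(OCOC)cc1
F4 | step 5 | 3-(ArB)-3-[6-chloro-2-{[4-(MOMO)phenyl]ethynyl}-3-(TBSOCH2)phenyl]propanal | O=CCC(c1ccc(OCOC)cc1)c1c(Cl)ccc(CO[Si](C)(C)C(C)(C)C)c1C#Cc1ccc(OCOC)cc1
F5 | step 2 | 2-bromo-6-chloro-3-(TBSOCH2)benzaldehyde | O=Cc1c(Cl)ccc(CO[Si](C)(C)C(C)(C)C)c1Br
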